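**Retrosynthetic overview**
- The target comes from its 5,7-di-O-methyl ether. The phenols travel as methyl ethers through all the base chemistry and are freed in the last step.
- The key disconnection is C2–C1′. Chromone C2 is normally the electrophilic Michael terminus and a masked acyl carbon. Here it is used as a carbanion (a metalated enol ether, which is an acyl-anion and β-acylvinyl-anion equivalent) and joined to the equally electrophilic C1 of 1-bromoheptadecane.
- 5,7-Dimethoxy-6,8-dimethylchromone comes from an o-hydroxyacetophenone plus one carbon from an amide acetal, by enaminone cyclisation.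
- The acetophenone comes from Friedel–Crafts acetylation and ortho-demethylation of 1,3,5-trimethoxy-2,4-dimethylbenzene. That arene comes from two ortho-lithiation/methylation cycles on 1,3,5-trimethoxybenzene.
- Ring order: the benzene ring is bought. The pyranone ring is the only ring formed (step 3), before the key C–C bond.

Assumption: the target has no stereocentre and no stereogenic double bond, so it is achiral and the route needs no stereocontrol.

Step 1
Reactants: 1 1,3,5-trimethoxybenzene
Product: 5 1,3,5-trimethoxy-2,4-dimethylbenzene, via 2,4,6-trimethoxyphenyllithium 2 (not isolated), via 2,4,6-trimethoxytoluene 3 (not isolated), via 2,4,6-trimethoxy-3-methylphenyllithium 4 (not isolated)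
Conditions: n-BuLi (1.05 equiv), THF, 0 °C to rt, 1 h; MeI (1.05 equiv), 0 °C; then n-BuLi (1.15 equiv), 0 °C to rt, 2 h; MeI (1.5 equiv), 0 °C to rt, same flask
Reagents that add atoms: iodomethane, CI
Why: This is directed ortho-metalation, in which each ring C–H of 1 and of 3 lies between two OMe groups, so n-BuLi lithiates the ring rather than the benzylic CH3, and the aryllithium is methylated by SN2 on MeI; two cycles in one flask place both C-methyl groups and no stereocentre is formed.

Step 2
Reactants: 5 1,3,5-trimethoxy-2,4-dimethylbenzene
Product: 7 1-(2-hydroxy-4,6-dimethoxy-3,5-dimethylphenyl)ethan-1-one, via 2,4,6-trimethoxy-3,5-dimethylacetophenone 6 (not isolated)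
Conditions: AcCl (1.2 equiv), AlCl3 (2.5 equiv), CH2Cl2, 0 °C to reflux, 3 h; ice-water
Reagents that add atoms: acetyl chloride, CC(=O)Cl
Why: Friedel–Crafts acylation occurs at the only free, triply activated ring position, and AlCl3 then cleaves one of the two symmetry-equivalent OMe groups ortho to the new ketone under chelation control, stopping there because the aluminium is held in the six-membered chelate; no stereocentre is formed.

Step 3
Reactants: 7 1-(2-hydroxy-4,6-dimethoxy-3,5-dimethylphenyl)ethan-1-one
Product: 9 5,7-dimethoxy-6,8-dimethyl-4H-chromen-4-one, via (E)-dimethylaminovinyl ketone 8 (not isolated)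
Conditions: Me2NCH(OMe)2 (3 equiv), toluene, 110 °C, 4 h; evaporate; conc. HCl, CH2Cl2, 40 °C, 1 h
Reagents that add atoms: N,N-dimethylformamide dimethyl acetal, COC(OC)N(C)C
Why: This is the enaminone chromone synthesis, in which the methyl ketone condenses with the amide acetal and acid then triggers 6-endo oxa-Michael addition of the free phenol with loss of Me2NH, closing the pyranone ring and leaving C2–H free for the next step; no stereocentre is formed.

Step 4
Reactants: 9 5,7-dimethoxy-6,8-dimethyl-4H-chromen-4-one; 10 1-bromoheptadecane
Product: 13 2-heptadecyl-5,7-dimethoxy-6,8-dimethyl-4H-chromen-4-one, via 2-lithiochromone 11 (not isolated), via chromon-2-ylzinc chloride 12 (not isolated)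
Conditions: lithium 2,2,6,6-tetramethylpiperidide (1.2 equiv, from 2,2,6,6-tetramethylpiperidine + n-BuLi, THF, 0 °C) added to 9 + ZnCl2·2LiCl (1.1 equiv), THF, −78 °C, then rt; then 10 (1.3 equiv), Pd2(dba)3 (2 mol%), PCyp3 (8 mol%), N-methylimidazole (1.2 equiv), THF/NMP 2:1, 80 °C, 14 h
Reagents that add atoms: none
Why: C2–H (sp2, α to the ring oxygen, β to the carbonyl) is the most acidic C–H, so the hindered amide deprotonates it rather than adding to it, giving a metalated enol ether (an acyl-anion and β-acylvinyl-anion equivalent) that ZnCl2 traps in situ before it can attack a second chromone, and a Negishi sp2–sp3 coupling (SN2-type oxidative addition of the primary bromide to electron-rich zerovalent palladium bearing PCyp3, which slows β-hydride elimination) joins it to C1 of 10; C2-metalation of chromones and alkyl-halide Negishi coupling of alkenyl- and arylzinc halides are both known reaction types, only their combination on this substrate is untested, and no stereocentre is formed.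

Step 5
Reactants: 13 2-heptadecyl-5,7-dimethoxy-6,8-dimethyl-4H-chromen-4-one
Product: 14 2-heptadecyl-5,7-dihydroxy-6,8-dimethyl-4H-chromen-4-one
Conditions: BBr3 (5 equiv), CH2Cl2, −78 °C to rt, 12 h; MeOH, then water
Reagents that add atoms: none
Why: This is Lewis-acid aryl methyl ether cleavage, fast at the 5-OMe through carbonyl chelation and complete at the twisted 7-OMe at rt; the pyranone and the alkyl chain are inert, and any acid-induced ring opening and reclosure (Wessely–Moser) is degenerate because of the symmetric 6,8-dimethyl-5,7-dioxy pattern, and no stereocentre is present.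

**Compound list**
1 | 1,3,5-trimethoxybenzene | COc1cc(OC)cc(OC)c1 | starting material
2 | 2,4,6-trimethoxyphenyllithium | [Li]c1c(OC)cc(OC)cc1OC | intermediate
3 | 2,4,6-trimethoxytoluene | Cc1c(OC)cc(OC)cc1OC | intermediate
4 | 2,4,6-trimethoxy-3-methylphenyllithium | [Li]c1c(OC)cc(OC)c(C)c1OC | intermediate
5 | 1,3,5-trimethoxy-2,4-dimethylbenzene | COc1cc(OC)c(C)c(OC)c1C | intermediate
6 | 1-(2,4,6-trimethoxy-3,5-dimethylphenyl)ethan-1-one | CC(=O)c1c(OC)c(C)c(OC)c(C)c1OC | intermediate
7 | 1-(2-hydroxy-4,6-dimethoxy-3,5-dimethylphenyl)ethan-1-one | CC(=O)c1c(O)c(C)c(OC)c(C)c1OC | intermediate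
8 | (E)-3-(dimethylamino)-1-(2-hydroxy-4,6-dimethoxy-3,5-dimethylphenyl)prop-2-en-1-one | CN(C)/C=C/C(=O)c1c(O)c(C)c(OC)c(C)c1OC | intermediate
9 | 5,7-dimethoxy-6,8-dimethyl-4H-chromen-4-one | c1cc(=O)c2c(OC)c(C)c(OC)c(C)c2o1 | intermediate
10 | 1-bromoheptadecane | CCCCCCCCCCCCCCCCCBr | starting material
11 | (5,7-dimethoxy-6,8-dimethyl-4-oxo-4H-chromen-2-yl)lithium | [Li]c1cc(=O)c2c(OC)c(C)c(OC)c(C)c2o1 | intermediate
12 | chloro(5,7-dimethoxy-6,8-dimethyl-4-oxo-4H-chromen-2-yl)zinc | Cl[Zn]c1cc(=O)c2c(OC)c(C)c(OC)c(C)c2o1 | intermediate
13 | 2-heptadecyl-5,7-dimethoxy-6,8-dimethyl-4H-chromen-4-one | CCCCCCCCCCCCCCCCCc1cc(=O)c2c(OC)c(C)c(OC)c(C)c2o1 | intermediate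
14 | 2-heptadecyl-5,7-dihydroxy-6,8-dimethyl-4H-chromen-4-one (achiral) | CCCCCCCCCCCCCCCCCc1cc(=O)c2c(O)c(C)c(O)c(C)c2o1 | target

**Total step count:** 5. **Longest linear sequence:** 5 (1 → 5 → 7 → 9 → 13 → 14).

**The three steps most likely to fail**

The key coupling (step 4) is the riskiest.
- The electron-poor zinc reagent 12 may transmetalate slowly at 80 °C. In that case β-hydride elimination of the alkylpalladium species or protodezincation could win.
- The fallback sets out from 9, which is metalated exactly as before to 12, and comes back at 13. It keeps the C2 carbanion but replaces the two-electron alkyl halide coupling with a radical decarboxylative one.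
- Stearic acid is esterified (N-hydroxyphthalimide, N,N′-diisopropylcarbodiimide, cat. DMAP, CH2Cl2, rt) to 1,3-dioxoisoindolin-2-yl octadecanoate F1.
- This ester is treated with 12 (2 equiv), Ni(acac)2 (10 mol%) and 2,2′-bipyridine (10 mol%) in THF/DMF at rt. The heptadecyl radical released on decarboxylation is captured at nickel and coupled to the chromon-2-yl group.
- This also replaces the odd-chain bromide with a commodity acid.

The one-pot double methylation (step 1) is second.
- Incomplete lithiation in either cycle would give mono-, di- and trimethyl mixtures that are hard to separate.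
- The fallback sets out from 1 and comes back at 5. It replaces deprotonation with electrophilic halogenation and cross-coupling.
- NBS (2.05 equiv, MeCN, 0 °C to rt) gives crystalline 2,4-dibromo-1,3,5-trimethoxybenzene F2.
- A twofold Negishi methylation (MeZnCl, 3 equiv; Pd(P(t-Bu)3)2, 3 mol%; THF/NMP, 80 °C) then delivers 5.

The acylation/demethylation (step 2) is third.
- The ring position is crowded, and AlCl3 may also cleave the hindered 4-OMe.
- The fallback sets out from 5 and comes back at 7. It replaces electrophilic substitution with an anionic acylation.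
- n-BuLi/TMEDA (THF, 0 °C) removes the last ring proton, which lies between two OMe groups, to give 2,4,6-trimethoxy-3,5-dimethylphenyllithium F3.
- N-Methoxy-N-methylacetamide converts it into ketone 6, which is isolated this time.
- BCl3 (1.1 equiv, CH2Cl2, −78 to 0 °C) then removes only one ortho-methyl group to give 7.

**Further compounds**
F1 | step 4 | 1,3-dioxoisoindolin-2-yl octadecanoate | CCCCCCCCCCCCCCCCCC(=O)ON1C(=O)c2ccccc2C1=O
F2 | step 1 | 2,4-dibromo-1,3,5-trimethoxybenzene | COc1cc(OC)c(Br)c(OC)c1Br
F3 | step 2 | 2,4,6-trimethoxy-3,5-dimethylphenyllithium | [Li]c1c(OC)c(C)c(OC)c(C)c1OC
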